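**Retrosynthetic overview**

- The acid comes from its methyl ester by saponification.
- The only ring, the dihydropyran, is closed late (step 7) through the O1–C2 bond. The hydroxylated C-methyl of the all-E polyprenyl chain attacks the oxidised terminal unit in a 6-exo SN2'-type etherification, as the biosynthesis presumably does. It is run as a palladium-catalysed dynamic kinetic asymmetric cyclisation of a racemic Morita–Baylis–Hillman (MBH) carbonate, which sets C2 as R.
- The MBH unit comes from a β,γ-unsaturated aldehyde and an α-aluminated acrylate.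
- The Z-trisubstituted olefin (CH2O cis to the chain) comes from a Wittig reaction of an α-silyloxy ketone with a three-carbon acetal ylide.
- The ketone comes from trans,trans-farnesyl bromide and the kinetic enolate of silyloxyacetone.

Assumption: the (R,R)-ligand is taken to give the (2R)-ether; if the first run shows the opposite sense, the mirror-image ligand is used with no other change.

**Step 1**
Reactants: 1 1-[(tert-butyldimethylsilyl)oxy]propan-2-one; 2 (2E,6E)-1-bromo-3,7,11-trimethyldodeca-2,6,10-triene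
Product: 4 (5E,9E)-1-[(tert-butyldimethylsilyl)oxy]-6,10,14-trimethylpentadeca-5,9,13-trien-2-one, via lithium enolate 3 (not isolated)
Conditions: LiN(iPr)2 (2.0 equiv), 1 (2.1 equiv), THF, −78 °C; then 2 (1.0 equiv), DMPU, −78 → −20 °C
Reagents that add atoms: none
Why: Kinetic enolate alkylation (SN2): the amide base deprotonates the unhindered methyl rather than the silyloxy-bearing CH2, the primary allylic bromide reacts at C1 without transposition so both E-olefins are kept, and excess enolate suppresses dialkylation.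

**Step 2**
Reactants: 4 (5E,9E)-1-[(tert-butyldimethylsilyl)oxy]-6,10,14-trimethylpentadeca-5,9,13-trien-2-one; 5 [2-(1,3-dioxolan-2-yl)ethyl]triphenylphosphonium bromide
Product: 7 2-[(2Z,6E,10E)-3-{[(tert-butyldimethylsilyl)oxy]methyl}-7,11,15-trimethylhexadeca-2,6,10,14-tetraen-1-yl]-1,3-dioxolane, via phosphorus ylide 6 (not isolated)
Conditions: 5 (1.5 equiv), KN(SiMe3)2 (1.45 equiv), THF, −78 → 0 °C; then 4, −78 °C → rt
Reagents that add atoms: none
Why: Wittig olefination with a non-stabilised ylide: α-alkoxy and α-silyloxy ketones give the trisubstituted olefin with the CH2OSi group cis to the new chain (Z), which is the geometry the later six-ring closure needs; the minor E isomer is removed by chromatography.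

**Step 3**
Reactants: 7 2-[(2Z,6E,10E)-3-{[(tert-butyldimethylsilyl)oxy]methyl}-7,11,15-trimethylhexadeca-2,6,10,14-tetraen-1-yl]-1,3-dioxolane
Product: 9 (3Z,7E,11E)-4-{[(tert-butyldimethylsilyl)oxy]methyl}-8,12,16-trimethylheptadeca-3,7,11,15-tetraenal, via collidinium salt 8 (not isolated)
Conditions: Et3SiOSO2CF3 (2 equiv), 2,4,6-collidine (3 equiv), CH2Cl2, 0 °C; then H2O, rt
Reagents that add atoms: water, O
Why: Silyl triflate/pyridine-base acetal cleavage: the dioxolane opens to an oxocarbenium ion that is trapped as pyridinium N,O-acetal 8 and hydrolysed by water under weakly basic conditions, so the TBS ether survives and the β,γ-unsaturated aldehyde does not move into conjugation; 9 is used crude at once.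

**Step 4**
Reactants: 9 (3Z,7E,11E)-4-{[(tert-butyldimethylsilyl)oxy]methyl}-8,12,16-trimethylheptadeca-3,7,11,15-tetraenal; 10 methyl prop-2-ynoate
Product: 13 methyl (5Z,9E,13E)-6-{[(tert-butyldimethylsilyl)oxy]methyl}-3-hydroxy-10,14,18-trimethyl-2-methylidenenonadeca-5,9,13,17-tetraenoate (racemic), via vinylalane 11 (not isolated), via aluminium alkoxide 12 (not isolated)
Conditions: iBu2AlH (1.5 equiv), N-methylmorpholine N-oxide (1.5 equiv), 10 (1.6 equiv), THF, 0 °C; then 9, 0 °C → rt; aq. KNaC4H4O6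
Reagents that add atoms: none
Why: Hydroalumination of the propiolate gives the α-aluminated acrylate, which adds to the aldehyde as a non-basic Morita–Baylis–Hillman surrogate (vinylalumination) and so avoids the amine base that would conjugate the skipped enal; the carbinol centre is formed racemic on purpose because step 7 is enantioconvergent.

**Step 5**
Reactants: 13 methyl (5Z,9E,13E)-6-{[(tert-butyldimethylsilyl)oxy]methyl}-3-hydroxy-10,14,18-trimethyl-2-methylidenenonadeca-5,9,13,17-tetraenoate (racemic)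
Product: 14 methyl (5Z,9E,13E)-3-[(tert-butoxycarbonyl)oxy]-6-{[(tert-butyldimethylsilyl)oxy]methyl}-10,14,18-trimethyl-2-methylidenenonadeca-5,9,13,17-tetraenoate (racemic)
Conditions: Boc2O (1.5 equiv), DMAP (0.1 equiv), CH2Cl2, 0 °C → rt
Reagents that add atoms: di-tert-butyl dicarbonate, CC(C)(C)OC(=O)OC(=O)OC(C)(C)C
Why: DMAP-catalysed O-acylation of the secondary allylic alcohol to the tert-butyl carbonate, which later serves as leaving group and as internal source of base.

**Step 6**
Reactants: 14 methyl (5Z,9E,13E)-3-[(tert-butoxycarbonyl)oxy]-6-{[(tert-butyldimethylsilyl)oxy]methyl}-10,14,18-trimethyl-2-methylidenenonadeca-5,9,13,17-tetraenoate (racemic)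
Product: 15 methyl (5Z,9E,13E)-3-[(tert-butoxycarbonyl)oxy]-6-(hydroxymethyl)-10,14,18-trimethyl-2-methylidenenonadeca-5,9,13,17-tetraenoate (racemic)
Conditions: HF·pyridine, pyridine, THF, 0 °C → rt
Reagents that add atoms: none
Why: Fluoride-mediated desilylation under buffered, slightly acidic conditions frees the primary allylic hydroxyl and leaves the carbonate, the acrylate and the skipped diene untouched.

**Step 7**
Reactants: 15 methyl (5Z,9E,13E)-3-[(tert-butoxycarbonyl)oxy]-6-(hydroxymethyl)-10,14,18-trimethyl-2-methylidenenonadeca-5,9,13,17-tetraenoate (racemic)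
Product: 17 methyl 2-[(2R)-5-[(3E,7E)-4,8,12-trimethyltrideca-3,7,11-trien-1-yl]-3,6-dihydro-2H-pyran-2-yl]prop-2-enoate, via π-allylpalladium alkoxide 16 (not isolated)
Conditions: Pd2(dba)3·CHCl3 (2.5 mol %), (R,R)-DACH-phenyl Trost ligand (7.5 mol %), CH2Cl2 (0.02 M, degassed), rt
Reagents that add atoms: none
Why: Proposed new method: intramolecular version of the palladium-catalysed dynamic kinetic asymmetric allylic etherification (Tsuji–Trost type) of Morita–Baylis–Hillman carbonates; zerovalent palladium ionises either enantiomer of 15 to the 2-(methoxycarbonyl)allyl complex, CO2 is lost and tert-butoxide deprotonates the primary hydroxyl to give 16, the diastereomeric allyl complexes interconvert by η3–η1–η3 slippage through the unsubstituted CH2 terminus faster than they cyclise, and the alkoxide attacks the substituted terminus 6-exo (the alternative is an eight-membered ring) in the ligand-controlled, enantio-determining step that sets C2 as R; the closest known chemistry is the intermolecular etherification of such carbonates with primary aliphatic alcohols under this catalyst, together with palladium-catalysed asymmetric cycloetherifications.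

**Step 8**
Reactants: 17 methyl 2-[(2R)-5-[(3E,7E)-4,8,12-trimethyltrideca-3,7,11-trien-1-yl]-3,6-dihydro-2H-pyran-2-yl]prop-2-enoate
Product: 19 2-[(2R)-5-[(3E,7E)-4,8,12-trimethyltrideca-3,7,11-trien-1-yl]-3,6-dihydro-2H-pyran-2-yl]prop-2-enoic acid, via lithium carboxylate 18 (not isolated)
Conditions: LiOH (5 equiv), THF/MeOH/H2O (3:1:1), 0 °C → rt; then 1 M HCl to pH 3, 0 °C
Reagents that add atoms: lithium hydroxide, [Li+].[OH-]
Why: Saponification (acyl-oxygen ester hydrolysis); the stereocentre is an ether carbon whose hydrogen is not enolisable (the ester sits on the central carbon of the allyl unit), so it is not scrambled.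

**Compound list**

1 | 1-[(tert-butyldimethylsilyl)oxy]propan-2-one | CC(=O)CO[Si](C)(C)C(C)(C)C | starting material
2 | (2E,6E)-1-bromo-3,7,11-trimethyldodeca-2,6,10-triene (trans,trans-farnesyl bromide) | BrC/C=C(\C)CC/C=C(\C)CCC=C(C)C | starting material
3 | lithium 3-[(tert-butyldimethylsilyl)oxy]prop-1-en-2-olate (kinetic enolate of 1, formed in the flask) | [Li]OC(=C)CO[Si](C)(C)C(C)(C)C | intermediate
4 | (5E,9E)-1-[(tert-butyldimethylsilyl)oxy]-6,10,14-trimethylpentadeca-5,9,13-trien-2-one | CC(C)(C)[Si](C)(C)OCC(=O)CC/C=C(\C)CC/C=C(\C)CCC=C(C)C | intermediate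
5 | [2-(1,3-dioxolan-2-yl)ethyl]triphenylphosphonium bromide | [Br-].c1ccc(cc1)[P+](CCC1OCCO1)(c1ccccc1)c1ccccc1 | starting material
6 | [2-(1,3-dioxolan-2-yl)ethylidene]triphenylphosphorane (ylide, formed in the flask) | c1ccc(cc1)P(=CCC1OCCO1)(c1ccccc1)c1ccccc1 | intermediate
7 | 2-[(2Z,6E,10E)-3-{[(tert-butyldimethylsilyl)oxy]methyl}-7,11,15-trimethylhexadeca-2,6,10,14-tetraen-1-yl]-1,3-dioxolane | CC(C)(C)[Si](C)(C)OC/C(=C\CC1OCCO1)CC/C=C(\C)CC/C=C(\C)CCC=C(C)C | intermediate
8 | 1-{(3Z,7E,11E)-4-{[(tert-butyldimethylsilyl)oxy]methyl}-8,12,16-trimethyl-1-[2-(triethylsilyloxy)ethoxy]heptadeca-3,7,11,15-tetraen-1-yl}-2,4,6-trimethylpyridinium trifluoromethanesulfonate (racemic, formed in the flask) | CC(C)(C)[Si](C)(C)OC/C(=C\CC(OCCO[Si](CC)(CC)CC)[n+]1c(C)cc(C)cc1C)CC/C=C(\C)CC/C=C(\C)CCC=C(C)C.[O-]S(=O)(=O)C(F)(F)F | intermediate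
9 | (3Z,7E,11E)-4-{[(tert-butyldimethylsilyl)oxy]methyl}-8,12,16-trimethylheptadeca-3,7,11,15-tetraenal | CC(C)(C)[Si](C)(C)OC/C(=C\CC=O)CC/C=C(\C)CC/C=C(\C)CCC=C(C)C | intermediate
10 | methyl prop-2-ynoate (methyl propiolate) | C#CC(=O)OC | starting material
11 | methyl 2-(diisobutylalumanyl)prop-2-enoate (formed in the flask) | C=C(C(=O)OC)[Al](CC(C)C)CC(C)C | intermediate
12 | diisobutylaluminium alkoxide of 13 (racemic, formed in the flask) | COC(=O)C(=C)C(O[Al](CC(C)C)CC(C)C)C/C=C(\CO[Si](C)(C)C(C)(C)C)CC/C=C(\C)CC/C=C(\C)CCC=C(C)C | intermediate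
13 | methyl (5Z,9E,13E)-6-{[(tert-butyldimethylsilyl)oxy]methyl}-3-hydroxy-10,14,18-trimethyl-2-methylidenenonadeca-5,9,13,17-tetraenoate (racemic at C3) | COC(=O)C(=C)C(O)C/C=C(\CO[Si](C)(C)C(C)(C)C)CC/C=C(\C)CC/C=C(\C)CCC=C(C)C | intermediate
14 | methyl (5Z,9E,13E)-3-[(tert-butoxycarbonyl)oxy]-6-{[(tert-butyldimethylsilyl)oxy]methyl}-10,14,18-trimethyl-2-methylidenenonadeca-5,9,13,17-tetraenoate (racemic at C3) | COC(=O)C(=C)C(OC(=O)OC(C)(C)C)C/C=C(\CO[Si](C)(C)C(C)(C)C)CC/C=C(\C)CC/C=C(\C)CCC=C(C)C | intermediate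
15 | methyl (5Z,9E,13E)-3-[(tert-butoxycarbonyl)oxy]-6-(hydroxymethyl)-10,14,18-trimethyl-2-methylidenenonadeca-5,9,13,17-tetraenoate (racemic at C3) | COC(=O)C(=C)C(OC(=O)OC(C)(C)C)C/C=C(\CO)CC/C=C(\C)CC/C=C(\C)CCC=C(C)C | intermediate
16 | zwitterionic [2-(methoxycarbonyl)allyl]palladium alkoxide carrying the (R,R)-Trost ligand, from 15 after loss of CO2 and tert-butanol (drawn as the σ-allyl form, formed in the flask) | COC(=O)C(=C)C(C/C=C(\C[O-])CC/C=C(\C)CC/C=C(\C)CCC=C(C)C)[Pd-]1[P+](c2ccccc2)(c2ccccc2)c2ccccc2C(=O)N[C@@H]2CCCC[C@H]2NC(=O)c2ccccc2[P+]1(c1ccccc1)c1ccccc1 | intermediate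
17 | methyl 2-[(2R)-5-[(3E,7E)-4,8,12-trimethyltrideca-3,7,11-trien-1-yl]-3,6-dihydro-2H-pyran-2-yl]prop-2-enoate | C=C(C(=O)OC)[C@H]1CC=C(CC/C=C(\C)CC/C=C(\C)CCC=C(C)C)CO1 | intermediate
18 | lithium 2-[(2R)-5-[(3E,7E)-4,8,12-trimethyltrideca-3,7,11-trien-1-yl]-3,6-dihydro-2H-pyran-2-yl]prop-2-enoate (formed in the flask) | C=C(C(=O)[O-])[C@H]1CC=C(CC/C=C(\C)CC/C=C(\C)CCC=C(C)C)CO1.[Li+] | intermediate
19 | 2-[(2R)-5-[(3E,7E)-4,8,12-trimethyltrideca-3,7,11-trien-1-yl]-3,6-dihydro-2H-pyran-2-yl]prop-2-enoic acid (CNP0171598.2) | C=C(C(=O)O)[C@H]1CC=C(CC/C=C(\C)CC/C=C(\C)CCC=C(C)C)CO1 | target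

**Step count and risks**

Total steps: 8. Longest linear sequence: 8 (1 and 2 to 19).

The three steps most likely to fail, each with its fallback:

- **Step 7 (ring closure).** The risks are modest enantioselectivity in the untested intramolecular setting, transfer of the carbonate to the primary alkoxide, and elimination of the allyl complex to a triene. The fallback sets out from 14. Water with (DHQ)2PHAL or (DHQD)2PHAL (10 mol %, dioxane, rt; whichever pseudo-enantiomer gives the R sense) effects a Lewis-base-catalysed asymmetric allylic hydroxylation (SN2'–SN2') and gives the (R)-alcohol F5. HF·pyridine then gives the (R)-diol F6. A Mitsunobu cyclodehydration (PPh3, DIAD, THF, 0 °C) activates the primary allylic hydroxyl, and the C3 hydroxyl closes the ring at the CH2 carbon with the stereocentre untouched. This comes back to the route at 17.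

- **Step 3 (acetal cleavage to the labile β,γ-unsaturated aldehyde 9).** The risks are partial loss of the TBS group and conjugation or decomposition of 9 before step 4. The fallback sets out from 7. Hydrolysis with 1 M HCl in THF removes both the acetal and the silyl ether and gives the lactol F3, a stable masked form of the hydroxy-aldehyde. Treatment of F3 with excess vinylalane 11 (3 equiv, THF, 0 °C → rt) gives the diol F4. Selective silylation of the primary allylic hydroxyl (TBSCl 1.05 equiv, imidazole, CH2Cl2, −20 °C) comes back to the route at 13.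

- **Step 1 (regioselective enolate alkylation).** The risks are deprotonation on the silyloxy side, proton exchange and dialkylation. The fallback sets out from 1. Condensation with Me2NNH2 (EtOH, rt) gives the dimethylhydrazone F1, whose aza-enolate (LiN(iPr)2, THF, −78 °C) forms reliably at the methyl and is alkylated by 2 to the alkylated hydrazone F2. Mild hydrolysis (aq. CuCl2, THF) comes back to the route at 4.

**Further compounds**

F1 | step 1 | 1-[(tert-butyldimethylsilyl)oxy]propan-2-one N,N-dimethylhydrazone | CN(C)N=C(C)CO[Si](C)(C)C(C)(C)C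
F2 | step 1 | (5E,9E)-1-[(tert-butyldimethylsilyl)oxy]-6,10,14-trimethylpentadeca-5,9,13-trien-2-one N,N-dimethylhydrazone | CN(C)N=C(CO[Si](C)(C)C(C)(C)C)CC/C=C(\C)CC/C=C(\C)CCC=C(C)C
F3 | step 3 | 5-[(3E,7E)-4,8,12-trimethyltrideca-3,7,11-trien-1-yl]-3,6-dihydro-2H-pyran-2-ol (racemic lactol) | OC1CC=C(CC/C=C(\C)CC/C=C(\C)CCC=C(C)C)CO1
F4 | step 3 | methyl (5Z,9E,13E)-3-hydroxy-6-(hydroxymethyl)-10,14,18-trimethyl-2-methylidenenonadeca-5,9,13,17-tetraenoate (racemic) | COC(=O)C(=C)C(O)C/C=C(\CO)CC/C=C(\C)CC/C=C(\C)CCC=C(C)C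
F5 | step 7 | methyl (3R,5Z,9E,13E)-6-{[(tert-butyldimethylsilyl)oxy]methyl}-3-hydroxy-10,14,18-trimethyl-2-methylidenenonadeca-5,9,13,17-tetraenoate | COC(=O)C(=C)[C@H](O)C/C=C(\CO[Si](C)(C)C(C)(C)C)CC/C=C(\C)CC/C=C(\C)CCC=C(C)C
F6 | step 7 | methyl (3R,5Z,9E,13E)-3-hydroxy-6-(hydroxymethyl)-10,14,18-trimethyl-2-methylidenenonadeca-5,9,13,17-tetraenoate | COC(=O)C(=C)[C@H](O)C/C=C(\CO)CC/C=C(\C)CC/C=C(\C)CCC=C(C)C
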